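**Retrosynthetic overview**

1. Locants: C6 (lactone O–CH), C7 (ring fusion), C8 (CH–O-tigloyl), C9 (CH2), C10/C1 (epoxide, C10 methylated), C2 (ketone), C3=C4 (Z, C4 methylated), C5 (carbinol); lactone carbons C11 (α), C12 (C=O), C13 (=CH2). Last events: tiglate on O8, and closure of the ten-membered ring at C2–C3 by an intramolecular Nozaki–Hiyama–Kishi reaction of a (Z)-vinyl iodide with an epoxy aldehyde, then oxidation.
2. The cis-fused α-methylene-γ-butyrolactone (O–C6–C7–C11–C12) is taken as the Baeyer–Villiger ring expansion of a 2-methylenecyclobutanone (C6–C12–C11–C7); the C6–C12 bond is temporary and oxygen is inserted into it.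
3. Key disconnection: the cyclobutanone is the [2+2] adduct of a ketene C6=C12=O (from a photochemical Wolff rearrangement) and the C7=C11 bond of a terminal allene C7=C11=C13. The enabling feature is that C6–C7 lies between the two oxygen-bearing carbons C5 and C8 and that H6/H7 are cis, so both partners can be hung on one temporary O5–Si(i-Pr)2–O8 bridge; its seven-membered ring enforces the cis fusion and relays both resident stereocentres.
4. Fragments: the ketene half from (R)-glyceraldehyde acetonide (C5; Z-iodoalkene C3=C4 by anti-carbomagnesiation); the allene half from a Noyori-reduced chloro-ynone (C8), Negishi carboalumination (C1=C10), Sharpless epoxidation (C1, C10) and Crabbé homologation (allene).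
5. Ring order: epoxide → silaketal ring and cyclobutanone together (key step) → lactone (ring expansion) → ten-membered ring → tether removed.

Key step: step 17

Remark: the target is treated as the open cis-γ-hydroxy enone that is drawn, not as a C2/O5 hemiketal; strongly acidic conditions are therefore avoided after step 21.

**Route**

Step 1
Reactants: 1 (R)-2,2-dimethyl-1,3-dioxolane-4-carbaldehyde
Product: 2 (S)-4-ethynyl-2,2-dimethyl-1,3-dioxolane
Conditions: dimethyl (1-diazo-2-oxopropyl)phosphonate, K2CO3, MeOH, 0 °C to rt
Reagents that add atoms: dimethyl (1-diazo-2-oxopropyl)phosphonate, COP(=O)(OC)C(=[N+]=[N-])C(C)=O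
Why: Ohira–Bestmann (Seyferth–Gilbert) homologation turns the aldehyde into the terminal alkyne under mild base, so the α-oxygenated stereocentre (the future C5) should be carried through unchanged.

Step 2
Reactants: 2 (S)-4-ethynyl-2,2-dimethyl-1,3-dioxolane
Product: 3 (S)-but-3-yne-1,2-diol
Conditions: 1 M aq HCl, THF, rt
Reagents that add atoms: none
Why: acid-catalysed acetonide hydrolysis frees the propargylic hydroxyl that must direct the next step, and no stereocentre is touched.

Step 3
Reactants: 3 (S)-but-3-yne-1,2-diol
Product: 5 (2S,3Z)-4-iodo-3-methylbut-3-ene-1,2-diol, via alkenylmagnesium bromide 4 (not isolated)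
Conditions: MeMgBr (4 equiv), CuI (10 mol %), THF/Et2O, −10 °C to rt; then I2, −40 to 0 °C
Reagents that add atoms: methylmagnesium bromide, C[Mg]Br; iodine, II
Why: copper-catalysed anti-carbomagnesiation of the propargylic alkoxide (five-membered magnesium chelate) should place methyl on the proximal carbon and magnesium on the terminal carbon cis to the carbinol, and iodinolysis with retention then fixes the Z geometry of the future C3=C4 bond.

Step 4
Reactants: 5 (2S,3Z)-4-iodo-3-methylbut-3-ene-1,2-diol
Product: 6 (2S,3Z)-2-hydroxy-4-iodo-3-methylbut-3-enoic acid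
Conditions: TEMPO (cat.), NaOCl (cat.), NaClO2, MeCN/phosphate buffer pH 6.7, 35 °C
Reagents that add atoms: sodium chlorite, [Na+].[O-]Cl=O
Why: the oxoammonium oxidation is selective for the primary alcohol and chlorite carries the aldehyde on to the acid (TEMPO/chlorite oxidation), which should leave the secondary allylic carbinol and its configuration untouched.

Step 5
Reactants: 6 (2S,3Z)-2-hydroxy-4-iodo-3-methylbut-3-enoic acid
Product: 7 methyl (2S,3Z)-2-hydroxy-4-iodo-3-methylbut-3-enoate (fragment A)
Conditions: TMSCHN2, MeOH/PhMe, 0 °C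
Reagents that add atoms: trimethylsilyldiazomethane, C[Si](C)(C)C=[N+]=[N-]
Why: esterification with the diazomethane surrogate is selective for the carboxylic acid and needs no base, so the α-stereocentre is not at risk.

Step 6
Reactants: 8 ethynyltriisopropylsilane; 9 2-chloro-N-methoxy-N-methylacetamide
Product: 10 1-chloro-4-(triisopropylsilyl)but-3-yn-2-one
Conditions: n-BuLi, THF, −78 °C; then 9, −78 to 0 °C; aq NH4Cl
Reagents that add atoms: none
Why: Weinreb amide acylation of the lithium acetylide should stop at the ketone because the chelated tetrahedral intermediate survives until work-up.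

Step 7
Reactants: 10 1-chloro-4-(triisopropylsilyl)but-3-yn-2-one
Product: 11 (S)-1-chloro-4-(triisopropylsilyl)but-3-yn-2-ol
Conditions: Ru[(R,R)-TsNCH(Ph)CH(Ph)NH](p-cymene) (1 mol %), i-PrOH, rt
Reagents that add atoms: none
Why: Noyori asymmetric transfer hydrogenation of the ynone, with the alkynyl group in the role of the aryl group of an aryl ketone, should give the (S)-chlorohydrin with the (R,R)-catalyst and so set the future C8 stereocentre.

Step 8
Reactants: 11 (S)-1-chloro-4-(triisopropylsilyl)but-3-yn-2-ol
Product: 13 (R)-1-(triisopropylsilyl)hexa-1,5-diyn-3-ol, via silylethynyloxirane 12 (not isolated)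
Conditions: LiC≡CH·H2NCH2CH2NH2 (3 equiv), DMSO, 0 °C to rt
Reagents that add atoms: lithium acetylide, [Li]C#C
Why: the alkoxide closes to the epoxide (intramolecular Williamson reaction) and the acetylide opens it by SN2 attack at the unsubstituted carbon, so the carbinol stereocentre is not involved.

Step 9
Reactants: 13 (R)-1-(triisopropylsilyl)hexa-1,5-diyn-3-ol
Product: 15 (2E,5R)-3-methyl-7-(triisopropylsilyl)hept-2-en-6-yne-1,5-diol, via alkenyldimethylalane 14 (not isolated)
Conditions: Me3Al (3.5 equiv), Cp2ZrCl2 (0.3 equiv), CH2Cl2, 0 °C to rt; then n-BuLi, (CH2O)n, THF, −78 °C to rt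
Reagents that add atoms: trimethylaluminium, C[Al](C)C; formaldehyde (as paraformaldehyde), C=O
Why: Negishi zirconium-catalysed carboalumination should add methyl and aluminium syn across the terminal alkyne only (the bulky silylalkyne is inert), and trapping the alkenylalanate with formaldehyde with retention gives the E allylic alcohol (future C1=C10 geometry).

Step 10
Reactants: 15 (2E,5R)-3-methyl-7-(triisopropylsilyl)hept-2-en-6-yne-1,5-diol
Product: 16 (2E,5R)-3-methylhept-2-en-6-yne-1,5-diol
Conditions: Bu4NF, THF, 0 °C to rt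
Reagents that add atoms: none
Why: fluoride-induced protodesilylation of the alkynylsilane frees the terminal alkyne at a stage where no other silicon group is present.

Step 11
Reactants: 16 (2E,5R)-3-methylhept-2-en-6-yne-1,5-diol
Product: 17 [(2R,3R)-3-[(2R)-2-hydroxybut-3-yn-1-yl]-3-methyloxiran-2-yl]methanol
Conditions: Ti(OiPr)4 (10 mol %), D-(−)-diethyl tartrate (12 mol %), t-BuOOH, 4 Å MS, CH2Cl2, −20 °C
Reagents that add atoms: tert-butyl hydroperoxide, CC(C)(C)OO
Why: Sharpless asymmetric epoxidation is specific for the primary allylic alcohol and reagent-controlled, and D-(−)-tartrate should deliver the (2R,3R)-epoxy alcohol from the E olefin, which sets C1 and C10 with C2 and C9 trans.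

Step 12
Reactants: 17 [(2R,3R)-3-[(2R)-2-hydroxybut-3-yn-1-yl]-3-methyloxiran-2-yl]methanol
Product: 18 (2R)-1-[(2R,3R)-2-methyl-3-{[(triethylsilyl)oxy]methyl}oxiran-2-yl]but-3-yn-2-ol
Conditions: Et3SiCl (1.05 equiv), imidazole, CH2Cl2, −40 °C
Reagents that add atoms: chlorotriethylsilane, CC[Si](Cl)(CC)CC
Why: silyl ether formation at low temperature should be selective for the primary over the secondary propargylic hydroxyl.

Step 13
Reactants: 18 (2R)-1-[(2R,3R)-2-methyl-3-{[(triethylsilyl)oxy]methyl}oxiran-2-yl]but-3-yn-2-ol
Product: 19 (2R)-1-[(2R,3R)-2-methyl-3-{[(triethylsilyl)oxy]methyl}oxiran-2-yl]penta-3,4-dien-2-ol (fragment B)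
Conditions: (CH2O)n, CuI (0.5 equiv), Cy2NH, 1,4-dioxane, reflux
Reagents that add atoms: formaldehyde (as paraformaldehyde), C=O
Why: Crabbé homologation (Mannich reaction to the propargylic amine, then copper-mediated hydride transfer with loss of the imine) converts the terminal alkyne into the terminal allene without touching C8.

Step 14
Reactants: 7 methyl (2S,3Z)-2-hydroxy-4-iodo-3-methylbut-3-enoate; 19 allenyl carbinol (fragment B)
Product: 21 silaketal ester (7 and 19 joined as O5–Si(i-Pr)2–O8), via chlorosilyl ether 20 (not isolated)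
Conditions: 7, i-Pr2SiCl2 (3 equiv), Et3N, DMAP (cat.), CH2Cl2, 0 °C; excess silane removed in vacuo; then 19, imidazole, DMF, rt
Reagents that add atoms: dichlorodiisopropylsilane, CC(C)[Si](Cl)(Cl)C(C)C
Why: stepwise silylation of two secondary alcohols with a dialkyldichlorosilane (temporary silicon tether) should give the unsymmetrical silaketal, the less nucleophilic α-hydroxy ester being silylated first with excess reagent; no stereocentre is affected.

Step 15
Reactants: 21 silaketal ester
Product: 22 silaketal carboxylic acid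
Conditions: Me3SnOH (5 equiv), 1,2-dichloroethane, 70 °C; cold 0.1 M HCl wash
Reagents that add atoms: trimethyltin hydroxide, C[Sn](C)(C)O
Why: methyl ester cleavage with Me3SnOH proceeds under near-neutral conditions, which should avoid epimerisation at the doubly activated C5 and spare the silaketal, the silyl ether, the epoxide and the allene.

Step 16
Reactants: 22 silaketal carboxylic acid
Product: 24 silaketal α-diazoketone, via mixed carbonic anhydride 23 (not isolated)
Conditions: ClCO2Et, Et3N, THF, −15 °C; then CH2N2 (Et2O, excess), −15 to 0 °C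
Reagents that add atoms: diazomethane, C=[N+]=[N-]
Why: acylation of diazomethane by the mixed anhydride (first stage of the Arndt–Eistert sequence) should give the α-diazoketone without an acid chloride, and the diazomethane carbon becomes C6.

Step 17
Reactants: 24 silaketal α-diazoketone
Product: 26 cis-fused 2-methylenecyclobutanone on the seven-membered silaketal, via ketene 25 (not isolated)
Conditions: hν (440–450 nm LED), PhMe (2 mM), 25 °C, then 70 °C until the ketene is consumed
Reagents that add atoms: none
Why: Proposed new method: visible light expels N2 and triggers the Wolff rearrangement (C5 migrates with retention), and the aldoketene C6=C12=O should then add thermally across the proximal C7=C11 bond of the allene in a concerted, asynchronous [2+2] cycloaddition in which the electrophilic ketene carbon C12 bonds to the central allene carbon C11 and C6 bonds to C7; the closest known reactions are intramolecular ketene–alkene and ketene–allene [2+2] cycloadditions of ketenes made by Wolff rearrangement or dehydrohalogenation and silicon-tethered cycloadditions, and what is new is the O–Si–O tether and the seven-membered ring. The cyclobutanone is closed by the [2+2] cycloaddition itself (ketene as the antarafacial partner), and the 1,3-dioxa-2-silepane is closed in the fused, 7-exo mode by the C6–C7 bond. C6 and C7 must become cis because a four-membered ring can only be cis-fused to the seven-membered ring, and their sense relative to C5 and C8 is set by both resident stereocentres together, each of which should keep its carbon chain (C4, C9) on the convex face, anti to the forming cyclobutanone (matched case). The step needs periselectivity over ketene dimerisation (high dilution), site selectivity for the proximal over the distal allene double bond (seven- against nine-membered tether ring) and the normal ketene regiochemistry (C12 to the central carbon), which the short silaketal tether and the polarity of the ketene should secure.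

Step 18
Reactants: 26 cis-fused 2-methylenecyclobutanone
Product: 27 cis-fused α-methylene-γ-butyrolactone on the silaketal
Conditions: mCPBA, NaHCO3, CH2Cl2, 0 °C
Reagents that add atoms: 3-chloroperbenzoic acid, O=C(OO)c1cccc(Cl)c1
Why: Baeyer–Villiger oxidation of the strained cyclobutanone is fast, and migration of the secondary sp3 carbon C6 rather than the vinylic C11, with retention at C6, should give the α-methylene-γ-butyrolactone, as is known for 2-methylenecyclobutanones.

Step 19
Reactants: 27 α-methylene-γ-butyrolactone with primary triethylsilyl ether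
Product: 28 α,β-epoxy aldehyde (C2)
Conditions: (COCl)2, DMSO, CH2Cl2, −78 to −30 °C; then Et3N, −78 to 0 °C
Reagents that add atoms: none
Why: under Swern conditions a primary triethylsilyl ether is cleaved and oxidised in one operation while the hindered secondary silaketal is inert, which should give the epoxy aldehyde directly.

Step 20
Reactants: 28 α,β-epoxy aldehyde bearing the (Z)-vinyl iodide
Product: 29 ten-membered allylic alcohol (both C2 epimers)
Conditions: CrCl2 (10 equiv), NiCl2 (2 mol %), DMSO/THF, rt, 2 mM, syringe-pump addition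
Reagents that add atoms: none
Why: the intramolecular Nozaki–Hiyama–Kishi reaction (nickel-catalysed formation of the alkenylchromium with retention of the Z geometry, then chemoselective addition to the aldehyde) should close the ten-membered ring, helped by the cis arrangement of both chains on the silaketal–lactone template; the new carbinol centre C2 is removed in the next step.

Step 21
Reactants: 29 ten-membered allylic alcohol
Product: 30 silaketal-bridged epoxy enone
Conditions: Dess–Martin periodinane, NaHCO3, CH2Cl2, 0 °C to rt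
Reagents that add atoms: none
Why: Dess–Martin oxidation should convert both C2 epimers into the same epoxy enone under buffered, non-basic conditions.

Step 22
Reactants: 30 silaketal-bridged epoxy enone
Product: 31 5,8-diol
Conditions: HF·pyridine, pyridine (excess), THF, 0 °C to rt
Reagents that add atoms: none
Why: fluoride cleavage of both Si–O bonds removes the temporary tether, and buffering with pyridine should protect the epoxy ketone and the cis-γ-hydroxy enone from acid.

Step 23
Reactants: 31 5,8-diol; 32 tigloyl chloride ((E)-2-methylbut-2-enoyl chloride)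
Product: 33 target (CNP0345622.1)
Conditions: 32 (1.1 equiv), pyridine, DMAP (cat.), CH2Cl2, −20 to 0 °C
Reagents that add atoms: none
Why: site-selective esterification should occur at the C8 hydroxyl, which is flanked by a methylene group, rather than at the allylic C5 hydroxyl, which is deactivated by the vicinal lactone oxygen and can hydrogen-bond to the C2 carbonyl.

**Compound list**

1 | (R)-2,2-dimethyl-1,3-dioxolane-4-carbaldehyde | O=C[C@H]1COC(C)(C)O1 | starting material
2 | (S)-4-ethynyl-2,2-dimethyl-1,3-dioxolane | C#C[C@H]1COC(C)(C)O1 | intermediate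
3 | (S)-but-3-yne-1,2-diol | C#C[C@H](O)CO | intermediate
4 | (Z)-alkenylmagnesium bromide, bis(bromomagnesium) alkoxide of 5 with MgBr in place of I | Br[Mg]O[C@@H](/C(C)=C\[Mg]Br)CO[Mg]Br | intermediate
5 | (2S,3Z)-4-iodo-3-methylbut-3-ene-1,2-diol | O[C@@H](/C(C)=C\I)CO | intermediate
6 | (2S,3Z)-2-hydroxy-4-iodo-3-methylbut-3-enoic acid | O[C@@H](/C(C)=C\I)C(=O)O | intermediate
7 | methyl (2S,3Z)-2-hydroxy-4-iodo-3-methylbut-3-enoate (fragment A) | O[C@@H](/C(C)=C\I)C(=O)OC | intermediate
8 | ethynyltriisopropylsilane | C#C[Si](C(C)C)(C(C)C)C(C)C | starting material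
9 | 2-chloro-N-methoxy-N-methylacetamide | ClCC(=O)N(C)OC | starting material
10 | 1-chloro-4-(triisopropylsilyl)but-3-yn-2-one | ClCC(=O)C#C[Si](C(C)C)(C(C)C)C(C)C | intermediate
11 | (S)-1-chloro-4-(triisopropylsilyl)but-3-yn-2-ol | ClC[C@H](C#C[Si](C(C)C)(C(C)C)C(C)C)O | intermediate
12 | (S)-2-[(triisopropylsilyl)ethynyl]oxirane | CC(C)[Si](C(C)C)(C(C)C)C#C[C@H]1CO1 | intermediate
13 | (R)-1-(triisopropylsilyl)hexa-1,5-diyn-3-ol | C#CC[C@H](C#C[Si](C(C)C)(C(C)C)C(C)C)O | intermediate
14 | (E)-alkenyldimethylalane, dimethylaluminium alkoxide (from syn-methylalumination of 13) | C[Al](C)/C=C(C)/C[C@H](C#C[Si](C(C)C)(C(C)C)C(C)C)O[Al](C)C | intermediate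
15 | (2E,5R)-3-methyl-7-(triisopropylsilyl)hept-2-en-6-yne-1,5-diol | OC/C=C(C)/C[C@H](C#C[Si](C(C)C)(C(C)C)C(C)C)O | intermediate
16 | (2E,5R)-3-methylhept-2-en-6-yne-1,5-diol | OC/C=C(C)/C[C@H](C#C)O | intermediate
17 | [(2R,3R)-3-[(2R)-2-hydroxybut-3-yn-1-yl]-3-methyloxiran-2-yl]methanol | OC[C@H]1O[C@]1(C)C[C@H](C#C)O | intermediate
18 | (2R)-1-[(2R,3R)-2-methyl-3-{[(triethylsilyl)oxy]methyl}oxiran-2-yl]but-3-yn-2-ol | CC[Si](CC)(CC)OC[C@H]1O[C@]1(C)C[C@H](C#C)O | intermediate
19 | (2R)-1-[(2R,3R)-2-methyl-3-{[(triethylsilyl)oxy]methyl}oxiran-2-yl]penta-3,4-dien-2-ol (fragment B) | CC[Si](CC)(CC)OC[C@H]1O[C@]1(C)C[C@H](C=C=C)O | intermediate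
20 | methyl (2S,3Z)-2-{[chloro(diisopropyl)silyl]oxy}-4-iodo-3-methylbut-3-enoate | Cl[Si](C(C)C)(C(C)C)O[C@@H](/C(C)=C\I)C(=O)OC | intermediate
21 | silaketal ester: 7 and 19 linked through their secondary oxygens (O5, O8) by Si(i-Pr)2; stereocentres as in 7 and 19 | CC[Si](CC)(CC)OC[C@H]1O[C@]1(C)C[C@H](C=C=C)O[Si](C(C)C)(C(C)C)O[C@@H](/C(C)=C\I)C(=O)OC | intermediate
22 | silaketal carboxylic acid (CO2H in place of CO2Me of 21) | CC[Si](CC)(CC)OC[C@H]1O[C@]1(C)C[C@H](C=C=C)O[Si](C(C)C)(C(C)C)O[C@@H](/C(C)=C\I)C(=O)O | intermediate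
23 | mixed ethyl carbonic anhydride of 22 | CC[Si](CC)(CC)OC[C@H]1O[C@]1(C)C[C@H](C=C=C)O[Si](C(C)C)(C(C)C)O[C@@H](/C(C)=C\I)C(=O)OC(=O)OCC | intermediate
24 | silaketal α-diazoketone (C5–C12(=O)–C6H=N2; allene on C8) | CC[Si](CC)(CC)OC[C@H]1O[C@]1(C)C[C@H](C=C=C)O[Si](C(C)C)(C(C)C)O[C@@H](/C(C)=C\I)C(=O)C=[N+]=[N-] | intermediate
25 | silaketal ketene (C5–C6H=C12=O; allene on C8) | CC[Si](CC)(CC)OC[C@H]1O[C@]1(C)C[C@H](C=C=C)O[Si](C(C)C)(C(C)C)O[C@@H](/C(C)=C\I)C=C=O | intermediate
26 | cis-fused 2-methylenecyclobutanone (C12=O, C11=CH2, C6, C7) on the seven-membered O5–Si(i-Pr)2–O8 ring; C5 carries the (Z)-1-iodoprop-1-en-2-yl group, C8 the CH2–epoxide–CH2OSiEt3 chain; H6/H7 cis, syn to both chains | CC[Si](CC)(CC)OC[C@H]1O[C@]1(C)C[C@H]2O[Si](C(C)C)(C(C)C)O[C@@H](/C(C)=C\I)[C@@H]3C(=O)C(=C)[C@H]23 | intermediate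
27 | cis-fused α-methylene-γ-butyrolactone (O inserted between C6 and C12 of 26) on the silaketal | CC[Si](CC)(CC)OC[C@H]1O[C@]1(C)C[C@H]2O[Si](C(C)C)(C(C)C)O[C@@H](/C(C)=C\I)[C@@H]3OC(=O)C(=C)[C@H]23 | intermediate
28 | epoxy aldehyde (C2 CHO in place of CH2OSiEt3 of 27) | O=C[C@H]1O[C@]1(C)C[C@H]2O[Si](C(C)C)(C(C)C)O[C@@H](/C(C)=C\I)[C@@H]3OC(=O)C(=C)[C@H]23 | intermediate
29 | ten-membered ring allylic alcohol (C2–OH, both epimers), 3Z-ene, 1,10-epoxide, 6,7-cis-lactone, O5/O8 silaketal | C=C1C(=O)O[C@@H]2[C@H]1[C@H](O3)C[C@@]1(C)O[C@@H]1C(O)/C=C(/C)[C@@H]2O[Si]3(C(C)C)C(C)C | intermediate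
30 | silaketal-bridged epoxy enone (C2 ketone of 29) | C=C1C(=O)O[C@@H]2[C@H]1[C@H](O3)C[C@@]1(C)O[C@@H]1C(=O)/C=C(/C)[C@@H]2O[Si]3(C(C)C)C(C)C | intermediate
31 | 5,8-diol (des-tigloyl target) | C=C1C(=O)O[C@@H]2[C@H]1[C@H](O)C[C@@]1(C)O[C@@H]1C(=O)/C=C(/C)[C@@H]2O | intermediate
32 | tigloyl chloride, (E)-2-methylbut-2-enoyl chloride | C/C=C(\C)C(Cl)=O | starting material
33 | target CNP0345622.1: 1,10-epoxy-5-hydroxy-2-oxo-8-tigloyloxy-3Z,11(13)-diene 6,7-cis-lactone (C1 S, C5 S, C6 R, C7 R, C8 R, C10 R in the locants used here) | C=C1C(=O)O[C@@H]2[C@H]1[C@H](OC(=O)/C(C)=C/C)C[C@@]1(C)O[C@@H]1C(=O)/C=C(/C)[C@@H]2O | target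

**Step count and risks**

Total step count: 23. Longest linear sequence: 18 steps (steps 6–13, then 14–23).

Steps most likely to fail:

1. Step 17 (bears the label "Proposed new method:"). The ketene may dimerise or be hydrated faster than it closes the seven-membered ring, or it may add to the distal allene double bond; facial selectivity may also be incomplete. Fallback with known chemistry: set out from 21, reduce the ester with i-Bu2AlH (CH2Cl2, −78 °C) to the silaketal α-silyloxy aldehyde F1, and subject it to the allenic hetero-Pauson–Khand cyclocarbonylation (Mo(CO)6, DMSO, PhMe, 100 °C), which is known to turn allenyl aldehydes into cis-fused α-methylene-γ-butyrolactones. Here the aldehyde carbon becomes C6, its oxygen the ring oxygen, and CO supplies C12. The route is rejoined at 27.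

2. Step 20. The alkenylchromium may be protonated or reduced before the strained ten-membered ring closes, and intermolecular coupling may compete. Fallback that moves the ring closure to C3=C4: set out from 28, remove iodine (Pd(PPh3)4 cat., Bu3SnH added slowly, THF, 0 °C) to give the isopropenyl aldehyde F2. Add a vinyl group chemoselectively to the aldehyde (vinyl bromide, CrCl2, NiCl2 cat., DMSO) to give the divinyl carbinol-type allylic alcohol F3, and oxidise (Dess–Martin periodinane) to the vinyl ketone F4. Close the ring by ring-closing metathesis (second-generation Hoveyda–Grubbs catalyst, PhMe, 80 °C, 1 mM); the ten-membered ring should admit only the Z enone. The route is rejoined at 30.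

3. Step 23. Acylation may not discriminate enough between the two secondary hydroxyls, and the free C8 hydroxyl may attack the lactone under basic conditions. Fallback by a protecting-group detour: set out from 31 and silylate both hydroxyls (Et3SiOTf, 2,6-lutidine, CH2Cl2, −78 °C) to the bis(triethylsilyl) ether F5. Cleave the less hindered, more basic C8 silyl ether by controlled methanolysis (PPTS, MeOH/CH2Cl2, 0 °C; the other materials are recycled) to the 5-O-triethylsilyl alcohol F6. Esterify under forcing conditions (32, DMAP, or tiglic acid with 2,4,6-trichlorobenzoyl chloride, Et3N, DMAP) to the 5-O-triethylsilyl tiglate F7, and desilylate (HF·pyridine, pyridine, THF). The route is rejoined at 33.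

**Further compounds**

F1 | step 17 | silaketal α-silyloxy aldehyde (CHO in place of CO2Me of 21) | CC[Si](CC)(CC)OC[C@H]1O[C@]1(C)C[C@H](C=C=C)O[Si](C(C)C)(C(C)C)O[C@@H](/C(C)=C\I)C=O
F2 | step 20 | isopropenyl epoxy aldehyde (28 with H in place of I) | O=C[C@H]1O[C@]1(C)C[C@H]2O[Si](C(C)C)(C(C)C)O[C@@H](C(C)=C)[C@@H]3OC(=O)C(=C)[C@H]23
F3 | step 20 | allylic alcohol from vinyl addition to F2 (both C2 epimers) | C=CC(O)[C@H]1O[C@]1(C)C[C@H]2O[Si](C(C)C)(C(C)C)O[C@@H](C(C)=C)[C@@H]3OC(=O)C(=C)[C@H]23
F4 | step 20 | epoxy vinyl ketone (metathesis precursor) | C=CC(=O)[C@H]1O[C@]1(C)C[C@H]2O[Si](C(C)C)(C(C)C)O[C@@H](C(C)=C)[C@@H]3OC(=O)C(=C)[C@H]23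
F5 | step 23 | 5,8-bis-O-triethylsilyl ether of 31 | C=C1C(=O)O[C@@H]2[C@H]1[C@H](O[Si](CC)(CC)CC)C[C@@]1(C)O[C@@H]1C(=O)/C=C(/C)[C@@H]2O[Si](CC)(CC)CC
F6 | step 23 | 5-O-triethylsilyl ether of 31 | C=C1C(=O)O[C@@H]2[C@H]1[C@H](O)C[C@@]1(C)O[C@@H]1C(=O)/C=C(/C)[C@@H]2O[Si](CC)(CC)CC
F7 | step 23 | 5-O-triethylsilyl ether of 33 | C=C1C(=O)O[C@@H]2[C@H]1[C@H](OC(=O)/C(C)=C/C)C[C@@]1(C)O[C@@H]1C(=O)/C=C(/C)[C@@H]2O[Si](CC)(CC)CC
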